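**Retrosynthetic overview**
1. The chromene ring is formed last. Cutting C4–C4a and O1–C2 leads to 4,5,6-trimethoxybenzene-1,3-diol, whose only free ring carbon lies between the two OH groups, and a (Z)-3-methylpent-2-enal that carries the terpenoid ring.
2. The CH2CH2 link comes from a vinyl group on the quaternary carbon by hydroboration and B-alkyl Suzuki coupling.
3. The cyclohexene ring is formed first (locants: C1 quaternary, C2 CHMe, C3 =CMe, C4 =CH, C5 and C6 CH2). The C3 methyl comes from an enol triflate and that from a cyclohex-2-enone. The enone is made in one flask from an acyclic allylic alcohol acetal and (Z)-2-iodobut-2-ene by O-vinylation, Claisen shift and aldol condensation, which forms C1–C2 and C4–C5.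
4. Enabling feature: C1 carries a two-carbon side chain next to the CHMe carbon C2. With C3 as a ketone and the first two side-chain carbons as an (E)-alkene, O=C3–C2–C1–CH=CH is a Claisen retron. C3 and C5 stand 1,5 across C2–C1–C6, so the ketone methyl carbon (C4) closes the six-membered ring on C5.
5. Stereochemistry: one catalytic Et2Zn addition sets a carbinol centre that is relayed to C1 and C2 and then erased. Chromene C2 is set by a chiral Brønsted acid.

Key step: step 6

Assumption: the (R)-configured N-triflylphosphoramide of step 15 is taken to give the (R) centre at chromene C2; if the sense of induction is the opposite, its antipode is used.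

Step 1
Reactants: 1 4,4-dimethoxybutan-2-one; 2 triethyl phosphonoacetate
Product: 3 ethyl (2E)-5,5-dimethoxy-3-methylpent-2-enoate
Conditions: NaH, THF, 0 °C to rt; chromatography
Reagents that add atoms: none
Why: Horner–Wadsworth–Emmons olefination of the methyl ketone should favour the (E)-enoate (ester trans to the larger acetal arm), and the minor (Z)-isomer is removed by chromatography.

Step 2
Reactants: 3 ethyl (2E)-5,5-dimethoxy-3-methylpent-2-enoate
Product: 4 (2E)-5,5-dimethoxy-3-methylpent-2-en-1-ol
Conditions: i-Bu2AlH, CH2Cl2, −78 °C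
Reagents that add atoms: none
Why: 1,2-reduction of the enoate with an aluminium hydride at low temperature should leave the acetal and the alkene geometry untouched.

Step 3
Reactants: 4 (2E)-5,5-dimethoxy-3-methylpent-2-en-1-ol
Product: 5 (2E)-5,5-dimethoxy-3-methylpent-2-enal
Conditions: MnO2, CH2Cl2, rt
Reagents that add atoms: none
Why: allylic oxidation with activated MnO2 is neutral, so the acetal and the (E)-geometry should survive.

Step 4
Reactants: 5 (2E)-5,5-dimethoxy-3-methylpent-2-enal
Product: 6 (3R,4E)-7,7-dimethoxy-5-methylhept-4-en-3-ol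
Conditions: Et2Zn, (+)-3-exo-morpholinoisoborneol (5 mol %), hexane–toluene, 0 °C
Reagents that add atoms: diethylzinc, CC[Zn]CC
Why: ligand-accelerated enantioselective 1,2-addition of a dialkylzinc to a β,β-disubstituted enal, in which the amino-alkoxide zinc complex delivers ethyl to one aldehyde face and sets the (R)-carbinol centre.

Step 5
Reactants: 7 but-2-yne
Product: 9 (2Z)-2-iodobut-2-ene, via vinylstannane 8 (not isolated)
Conditions: Bu3SnH, [Cp*Ru(MeCN)3]PF6 (cat.), CH2Cl2, rt; then I2, 0 °C; distillation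
Reagents that add atoms: tributyltin hydride, CCCC[SnH](CCCC)CCCC (tin stays only in 8); iodine, [I][I]
Why: ruthenium-catalysed trans-hydrostannation places H and Sn on opposite sides of the symmetrical alkyne, and iododestannylation with retention gives the (Z)-iodide (iodine cis to the vinylic methyl group).

Step 6
Reactants: 6 (3R,4E)-7,7-dimethoxy-5-methylhept-4-en-3-ol; 9 (2Z)-2-iodobut-2-ene
Product: 13 (5S,6S)-5-[(1E)-but-1-en-1-yl]-5,6-dimethylcyclohex-2-en-1-one, via allyl vinyl ether 10 (not isolated), via keto acetal 11 (not isolated), via keto aldehyde 12 (not isolated)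
Conditions: CuI (10 mol %), 3,4,7,8-tetramethyl-1,10-phenanthroline (20 mol %), Cs2CO3, o-xylene, 120 °C; then TsOH·H2O (excess), THF–H2O, 65 °C, same flask
Reagents that add atoms: water, O (its oxygen stays only in 12)
Why: The copper catalyst couples the alkoxide of 6 with 9 with retention of the (Z)-geometry to give 10, which at 120 °C undergoes a [3,3]-sigmatropic Claisen shift that forms the congested C1–C2 bond and turns the temporary C–O tether into the C3 ketone of 11; the acid then hydrolyses the acetal to 12, and the ketone methyl carbon (C4) condenses with the aldehyde carbon (C5) with loss of water. The closest known reaction types are the domino copper-catalysed C–O coupling/Claisen rearrangement of allylic alcohols with vinyl iodides, which builds vicinal quaternary/tertiary centres, and the acid-mediated cyclodehydration of 5-oxoaldehydes to cyclohex-2-enones. The one ring closed, the carbocycle, forms by a 6-(enolendo)-exo-trig aldol addition followed by dehydration. C1 and C2 are set together in the chair transition state: the ethyl group on the (R)-carbinol carbon stays equatorial, which fixes the attacked face of the (E)-trisubstituted alkene (C1 = S, new side-chain alkene E), and the (Z)-enol ether holds its methyl group axial so that it ends cis to the C1 methyl group (C2 = S). The step needs chair over boat, intact alkene geometries, aldol regioselectivity and no enolisation towards C2: an axial ethyl group would clash with the axial C1 methyl group, both bond-forming events are stereospecific, every other aldol pairing in 12 would give a four-membered ring, and enolisation towards C2 is slowed by the neighbouring quaternary carbon.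

Step 7
Reactants: 13 (5S,6S)-5-[(1E)-but-1-en-1-yl]-5,6-dimethylcyclohex-2-en-1-one
Product: 15 (5S,6S)-5-[(1E)-but-1-en-1-yl]-5,6-dimethylcyclohex-1-en-1-yl trifluoromethanesulfonate, via lithium enolate 14 (not isolated)
Conditions: LiBH(s-Bu)3, THF, −78 °C; then N-(5-chloro-2-pyridyl)bis(trifluoromethanesulfonimide), −78 °C to 0 °C
Reagents that add atoms: N-(5-chloro-2-pyridyl)bis(trifluoromethanesulfonimide), FC(F)(F)S(=O)(=O)N(c1ccc(Cl)cn1)S(=O)(=O)C(F)(F)F; lithium tri-sec-butylborohydride, [Li+].CCC(C)[BH-](C(C)CC)C(C)CC (lithium stays only in 14)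
Why: conjugate hydride reduction of the β-unsubstituted cyclohexenone gives regiospecifically the enolate towards C4, and O-triflation traps it without any base that could epimerise C2.

Step 8
Reactants: 15 (5S,6S)-5-[(1E)-but-1-en-1-yl]-5,6-dimethylcyclohex-1-en-1-yl trifluoromethanesulfonate
Product: 16 (5S,6R)-5-[(1E)-but-1-en-1-yl]-1,5,6-trimethylcyclohex-1-ene
Conditions: MeMgBr, Fe(acac)3 (5 mol %), THF–NMP, −30 °C
Reagents that add atoms: methylmagnesium bromide, C[Mg]Br
Why: iron-catalysed cross-coupling of an alkenyl triflate with a methyl Grignard reagent installs the C3 methyl group with the double bond fixed at C3=C4 (the descriptor at C2 changes by priority only).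

Step 9
Reactants: 16 (5S,6R)-5-[(1E)-but-1-en-1-yl]-1,5,6-trimethylcyclohex-1-ene
Product: 17 (5S,6R)-5-ethenyl-1,5,6-trimethylcyclohex-1-ene
Conditions: ethylene (5 bar), second-generation Hoveyda–Grubbs catalyst (5 mol %), 1,4-benzoquinone (cat.), toluene, 60 °C
Reagents that add atoms: ethylene, C=C
Why: ethenolysis (cross-metathesis with ethylene) should cut the disubstituted side-chain alkene to the vinyl group, while the trisubstituted ring alkene is too hindered to react.

Step 10
Reactants: 18 but-2-yn-1-ol
Product: 20 (2Z)-3-iodobut-2-en-1-ol, via cyclic alkenylaluminate 19 (not isolated)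
Conditions: Na[AlH2(OCH2CH2OMe)2], Et2O, 0 °C to rt; then I2, −78 °C
Reagents that add atoms: sodium bis(2-methoxyethoxy)aluminium dihydride, [Na+].[H][Al-]([H])(OCCOC)OCCOC (stays only in 19); iodine, [I][I]
Why: hydroxyl-directed trans-hydroalumination of the propargylic alcohol gives a five-membered alkenylaluminate, and iodinolysis with retention gives the (Z)-iodide.

Step 11
Reactants: 17 (5S,6R)-5-ethenyl-1,5,6-trimethylcyclohex-1-ene; 20 (2Z)-3-iodobut-2-en-1-ol
Product: 22 (2Z)-3-methyl-5-[(1S,2S)-1,2,3-trimethylcyclohex-3-en-1-yl]pent-2-en-1-ol, via alkylborane 21 (not isolated)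
Conditions: 9-BBN-H, THF, rt; then 20, PdCl2(dppf), AsPh3, Cs2CO3, DMF–H2O, rt
Reagents that add atoms: 9-borabicyclo[3.3.1]nonane, [H]B1C2CCCC1CCC2 (boron stays only in 21)
Why: anti-Markovnikov hydroboration takes only the monosubstituted alkene, and the B-alkyl Suzuki–Miyaura coupling joins it to the vinyl iodide with retention of the (Z)-geometry.

Step 12
Reactants: 22 (2Z)-3-methyl-5-[(1S,2S)-1,2,3-trimethylcyclohex-3-en-1-yl]pent-2-en-1-ol
Product: 23 (2Z)-3-methyl-5-[(1S,2S)-1,2,3-trimethylcyclohex-3-en-1-yl]pent-2-enal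
Conditions: MnO2, CH2Cl2, 0 °C
Reagents that add atoms: none
Why: neutral allylic oxidation with MnO2 touches neither the isolated ring alkene nor the stereocentres.

Step 13
Reactants: 24 1,2,3-trimethoxybenzene
Product: 25 1,5-dibromo-2,3,4-trimethoxybenzene
Conditions: NBS (2.1 equiv), MeCN, rt
Reagents that add atoms: N-bromosuccinimide, O=C1CCC(=O)N1Br
Why: in this twofold electrophilic aromatic bromination each bromine enters ortho to one outer methoxy group and para to the other, which leaves free only the carbon between the two bromines.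

Step 14
Reactants: 25 1,5-dibromo-2,3,4-trimethoxybenzene
Product: 26 4,5,6-trimethoxybenzene-1,3-diol
Conditions: Cu(acac)2 (cat.), N,N'-bis(4-hydroxy-2,6-dimethylphenyl)oxalamide (cat.), LiOH·H2O, DMSO–H2O, 80 °C, argon; then dilute HCl
Reagents that add atoms: lithium hydroxide, [Li+].[OH-]
Why: copper-catalysed Ullmann-type hydroxylation of both aryl bromides gives the symmetrical resorcinol, which is handled under argon because it is electron-rich.

Step 15
Reactants: 23 (2Z)-3-methyl-5-[(1S,2S)-1,2,3-trimethylcyclohex-3-en-1-yl]pent-2-enal; 26 4,5,6-trimethoxybenzene-1,3-diol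
Product: 29 (2R)-6,7,8-trimethoxy-2-methyl-2-{2-[(1S,2S)-1,2,3-trimethylcyclohex-3-en-1-yl]ethyl}-2H-chromen-5-ol, via benzylic alcohol 27 (not isolated), via quinone methide 28 (not isolated)
Conditions: (R)-3,3'-bis(2,4,6-triisopropylphenyl)-1,1'-binaphthyl-2,2'-diyl N-triflylphosphoramide (10 mol %), 4 Å MS, toluene, −20 °C, dark
Reagents that add atoms: none
Why: Proposed new method: the acid should promote Friedel–Crafts hydroxyalkylation of 26 at its only free carbon to give 27, ionise 27 to the protonated form of 28, which stays hydrogen-bonded through its phenolic OH groups to the chiral phosphoramide anion, and that contact ion pair should close the O1–C2 bond (oxa-6π type) on one face to set the (R) centre. Because 26 is symmetrical, either OH gives the same product. The closest known reaction types are the racemic resorcinol/enal chromenylation (formal oxa-[3+3] annulation) and the chiral N-triflylphosphoramide-catalysed intramolecular allylic substitution that gives 2,2-disubstituted 2H-chromenes.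

**Compound list**
1 | 4,4-dimethoxybutan-2-one | CC(=O)CC(OC)OC | starting material
2 | triethyl phosphonoacetate | CCOC(=O)CP(=O)(OCC)OCC | starting material
3 | ethyl (2E)-5,5-dimethoxy-3-methylpent-2-enoate | CCOC(=O)/C=C(\C)CC(OC)OC | intermediate
4 | (2E)-5,5-dimethoxy-3-methylpent-2-en-1-ol | OC/C=C(\C)CC(OC)OC | intermediate
5 | (2E)-5,5-dimethoxy-3-methylpent-2-enal | O=C/C=C(\C)CC(OC)OC | intermediate
6 | (3R,4E)-7,7-dimethoxy-5-methylhept-4-en-3-ol | CC[C@@H](O)/C=C(\C)CC(OC)OC | intermediate
7 | but-2-yne | CC#CC | starting material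
8 | tributyl[(2Z)-but-2-en-2-yl]stannane | C/C=C(\[Sn](CCCC)(CCCC)CCCC)C | intermediate
9 | (2Z)-2-iodobut-2-ene | C/C=C(\I)C | intermediate
10 | (3R,4E)-3-[(2Z)-but-2-en-2-yloxy]-7,7-dimethoxy-5-methylhept-4-ene | CC[C@@H](O/C(C)=C\C)/C=C(\C)CC(OC)OC | intermediate
11 | (3S,4S,5E)-4-(2,2-dimethoxyethyl)-3,4-dimethyloct-5-en-2-one | CC/C=C/[C@](C)(CC(OC)OC)[C@H](C)C(C)=O | intermediate
12 | (3S,4E)-3-methyl-3-[(2S)-3-oxobutan-2-yl]hept-4-enal | CC/C=C/[C@](C)(CC=O)[C@H](C)C(C)=O | intermediate
13 | (5S,6S)-5-[(1E)-but-1-en-1-yl]-5,6-dimethylcyclohex-2-en-1-one | CC/C=C/[C@]1(C)CC=CC(=O)[C@H]1C | intermediate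
14 | lithium (5S,6S)-5-[(1E)-but-1-en-1-yl]-5,6-dimethylcyclohex-1-en-1-olate | CC/C=C/[C@]1(C)CCC=C(O[Li])[C@H]1C | intermediate
15 | (5S,6S)-5-[(1E)-but-1-en-1-yl]-5,6-dimethylcyclohex-1-en-1-yl trifluoromethanesulfonate | CC/C=C/[C@]1(C)CCC=C(OS(=O)(=O)C(F)(F)F)[C@H]1C | intermediate
16 | (5S,6R)-5-[(1E)-but-1-en-1-yl]-1,5,6-trimethylcyclohex-1-ene | CC/C=C/[C@]1(C)CCC=C(C)[C@H]1C | intermediate
17 | (5S,6R)-5-ethenyl-1,5,6-trimethylcyclohex-1-ene | C=C[C@]1(C)CCC=C(C)[C@H]1C | intermediate
18 | but-2-yn-1-ol | CC#CCO | starting material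
19 | sodium 2,2-bis(2-methoxyethoxy)-3-methyl-2,5-dihydro-1,2-oxaaluminol-2-uide (cyclic alkenylaluminate) | [Na+].CC1=CCO[Al-]1(OCCOC)OCCOC | intermediate
20 | (2Z)-3-iodobut-2-en-1-ol | I/C(C)=C\CO | intermediate
21 | 9-{2-[(1R,2S)-1,2,3-trimethylcyclohex-3-en-1-yl]ethyl}-9-borabicyclo[3.3.1]nonane (same spatial arrangement as 17) | B1(CC[C@]2(C)CCC=C(C)[C@H]2C)C3CCCC1CCC3 | intermediate
22 | (2Z)-3-methyl-5-[(1S,2S)-1,2,3-trimethylcyclohex-3-en-1-yl]pent-2-en-1-ol | OC/C=C(/C)CC[C@]1(C)CCC=C(C)[C@H]1C | intermediate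
23 | (2Z)-3-methyl-5-[(1S,2S)-1,2,3-trimethylcyclohex-3-en-1-yl]pent-2-enal | O=C/C=C(/C)CC[C@]1(C)CCC=C(C)[C@H]1C | intermediate
24 | 1,2,3-trimethoxybenzene | COc1cccc(OC)c1OC | starting material
25 | 1,5-dibromo-2,3,4-trimethoxybenzene | COc1c(Br)cc(Br)c(OC)c1OC | intermediate
26 | 4,5,6-trimethoxybenzene-1,3-diol | COc1c(O)cc(O)c(OC)c1OC | intermediate
27 | 2-{(2Z)-1-hydroxy-3-methyl-5-[(1S,2S)-1,2,3-trimethylcyclohex-3-en-1-yl]pent-2-en-1-yl}-4,5,6-trimethoxybenzene-1,3-diol (both carbinol epimers) | COc1c(O)c(C(O)/C=C(/C)CC[C@]2(C)CCC=C(C)[C@H]2C)c(O)c(OC)c1OC | intermediate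
28 | ortho-quinone methide formed from 27 by loss of water (5-hydroxy-2,3,4-trimethoxy-6-alkenylidenecyclohexa-2,4-dien-1-one) | COC1=C(OC)C(OC)=C(O)\C(=C\C=C(\C)CC[C@]2(C)CCC=C(C)[C@H]2C)C1=O | intermediate
29 | (2R)-6,7,8-trimethoxy-2-methyl-2-{2-[(1S,2S)-1,2,3-trimethylcyclohex-3-en-1-yl]ethyl}-2H-chromen-5-ol | COc1c(O)c2c(c(OC)c1OC)O[C@](C)(CC[C@]1(C)CCC=C(C)[C@H]1C)C=C2 | target

**Step count and risks**

Total step count: 15. Longest linear sequence: 11 (steps 1, 2, 3, 4, 6, 7, 8, 9, 11, 12, 15).

Steps most likely to fail: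

1. **Step 15.** The facial selectivity of the C–O ring closure may be poor for a centre that carries two alkyl groups, and the acid may racemise the product by reversible ring opening.
   - The fallback sets out from 22 and comes back at 29.
   - Sharpless epoxidation of 22 (Ti(OiPr)4, L-(+)-diethyl tartrate, t-BuOOH, 4 Å MS, −20 °C) gives the (2S,3R)-epoxy alcohol F1. In F1 the future chromene C2 already bears its oxygen in the right configuration.
   - Appel chlorination (PPh3, CCl4) gives the epoxy chloride F2. n-BuLi (3.5 equiv, THF, −35 °C) then induces a double elimination to the (R)-tertiary propargylic alcohol F3.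
   - Twofold bromination (NBS) of commercial 5-iodo-1,2,3-trimethoxybenzene gives 1,3-dibromo-2-iodo-4,5,6-trimethoxybenzene F4.
   - Sonogashira coupling of F3 with F4 at the C–I bond (PdCl2(PPh3)2, CuI, Et3N) gives the aryl alkyne F5. Semihydrogenation over Pd/CaCO3 poisoned with Pb(OAc)2 gives the (Z)-styrenyl alcohol F6.
   - Intramolecular palladium-catalysed C–O coupling (Pd(OAc)2, 2-(di-tert-butylphosphino)-1,1'-binaphthyl, Cs2CO3, toluene) at one of the two equivalent C–Br bonds closes the pyran ring without touching the C–O stereocentre and gives the 5-bromochromene F7.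
   - Copper-catalysed hydroxylation as in step 14 gives 29.

2. **Step 6.** O-vinylation of the hindered secondary alcohol may be slow, part of the rearrangement may pass through a boat transition state, and C2 may epimerise during the hot basic or acidic phase.
   - The fallback sets out from 6 and comes back at 11.
   - Acylation with propionyl chloride and pyridine gives the propanoate F8.
   - LDA in THF and Me3SiCl give the (E)-silyl ketene acetal F9, in which the methyl group is cis to the allylic oxygen, the same relative geometry as in 10.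
   - F9 undergoes the Ireland–Claisen rearrangement below room temperature to the acid F10.
   - Two equivalents of MeLi turn F10 into 11. Here 11 is isolated and cyclised to 13 in a separate, milder operation (wet oxalic acid on silica, then piperidinium acetate).

3. **Step 9.** The ruthenium alkylidene may fail to engage the alkene next to the quaternary carbon, or ruthenium hydrides may shift the double bond.
   - The fallback sets out from 15 and comes back at 17.
   - Lemieux–Johnson cleavage (OsO4 cat., NaIO4, 2,6-lutidine) of the electron-rich side-chain alkene of 15, whose enol triflate alkene is deactivated, gives the aldehyde F11.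
   - Wittig methylenation (Ph3P=CH2, −78 °C) gives the vinyl triflate F12.
   - Iron-catalysed methylation as in step 8 gives 17.

**Further compounds**
F1 | step 15 | [(2S,3R)-3-methyl-3-{2-[(1S,2S)-1,2,3-trimethylcyclohex-3-en-1-yl]ethyl}oxiran-2-yl]methanol | OC[C@@H]1O[C@]1(C)CC[C@]2(C)CCC=C(C)[C@H]2C
F2 | step 15 | (2R,3R)-2-(chloromethyl)-3-methyl-3-{2-[(1S,2S)-1,2,3-trimethylcyclohex-3-en-1-yl]ethyl}oxirane | ClC[C@@H]1O[C@]1(C)CC[C@]2(C)CCC=C(C)[C@H]2C
F3 | step 15 | (3R)-3-methyl-5-[(1S,2S)-1,2,3-trimethylcyclohex-3-en-1-yl]pent-1-yn-3-ol | C#C[C@](C)(O)CC[C@]1(C)CCC=C(C)[C@H]1C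
F4 | step 15 | 1,3-dibromo-2-iodo-4,5,6-trimethoxybenzene | COc1c(Br)c(I)c(Br)c(OC)c1OC
F5 | step 15 | (3R)-1-(2,6-dibromo-3,4,5-trimethoxyphenyl)-3-methyl-5-[(1S,2S)-1,2,3-trimethylcyclohex-3-en-1-yl]pent-1-yn-3-ol | COc1c(Br)c(C#C[C@](C)(O)CC[C@]2(C)CCC=C(C)[C@H]2C)c(Br)c(OC)c1OC
F6 | step 15 | (1Z,3R)-1-(2,6-dibromo-3,4,5-trimethoxyphenyl)-3-methyl-5-[(1S,2S)-1,2,3-trimethylcyclohex-3-en-1-yl]pent-1-en-3-ol | COc1c(Br)c(/C=C\[C@](C)(O)CC[C@]2(C)CCC=C(C)[C@H]2C)c(Br)c(OC)c1OC
F7 | step 15 | (2R)-5-bromo-6,7,8-trimethoxy-2-methyl-2-{2-[(1S,2S)-1,2,3-trimethylcyclohex-3-en-1-yl]ethyl}-2H-chromene | COc1c(Br)c2c(c(OC)c1OC)O[C@](C)(CC[C@]1(C)CCC=C(C)[C@H]1C)C=C2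
F8 | step 6 | (3R,4E)-7,7-dimethoxy-5-methylhept-4-en-3-yl propanoate | CC[C@@H](OC(=O)CC)/C=C(\C)CC(OC)OC
F9 | step 6 | (E)-trimethylsilyl ketene acetal of F8 | CC[C@@H](O/C(O[Si](C)(C)C)=C\C)/C=C(\C)CC(OC)OC
F10 | step 6 | (2S,3S,4E)-3-(2,2-dimethoxyethyl)-2,3-dimethylhept-4-enoic acid | CC/C=C/[C@](C)(CC(OC)OC)[C@H](C)C(=O)O
F11 | step 9 | (5R,6S)-5-formyl-5,6-dimethylcyclohex-1-en-1-yl trifluoromethanesulfonate (same spatial arrangement as 15) | O=C[C@]1(C)CCC=C(OS(=O)(=O)C(F)(F)F)[C@H]1C
F12 | step 9 | (5S,6S)-5-ethenyl-5,6-dimethylcyclohex-1-en-1-yl trifluoromethanesulfonate | C=C[C@]1(C)CCC=C(OS(=O)(=O)C(F)(F)F)[C@H]1C
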